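**Strategy.** Everything rests on forming the C6–C7 bond of ring B last in the carbocyclic core (eudesmane numbering: C4 ether carbon, C5/C10 ring fusion, C7 carbinol-bearing carbon). The key step exploits two features: C4 neighbours C5, so a C4 ketone turns exocyclic C6 into an enone terminus, and C11 is gem-dimethylated, so the C7=C11 olefin of a homoprenyl chain on quaternary C10 attacks C6 through C7. One Me2AlCl-promoted cyclization of this ring-A α-methylene ketone closes ring B, sets C7, leaves an isopropenyl handle and, after equilibration, the trans fusion at C5. The C4 ketone then becomes the α-face tertiary alkoxide, which is arylated; two cross-couplings finish the honokiol unit.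

Key step: step 3

Remark: eudesmane numbering is used for the terpenoid part (α = face opposite the C10 methyl group); 2-bromo-4-chloro-1-iodobenzene and 2-allyl-4-bromophenol are taken as purchasable.

**Step 1**
Reactants: 1 3-methylcyclohex-2-en-1-one; 2 5-bromo-2-methylpent-2-ene
Product: 5 (3R)-2-[(dimethylamino)methyl]-3-methyl-3-(4-methylpent-3-en-1-yl)cyclohexan-1-one (C2 epimers), via Grignard reagent 3 (not isolated), via bromomagnesium enolate 4 (not isolated)
Conditions: 2, Mg, Et2O, 35 °C; then 1, Cu(OTf)2 (3 mol %), chiral C2-symmetric imidazolinium chloride (NHC precursor, 4 mol %), Et2O, −30 °C; then CH2=NMe2+ I−, THF, −30 to 25 °C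
Reagents that add atoms: Eschenmoser's salt (N,N-dimethylmethyleneiminium iodide), C=[N+](C)C.[I-]
Why: Copper-catalysed asymmetric conjugate addition of a Grignard reagent to a β-substituted cyclohexenone should set the quaternary C10 centre under control of the chiral NHC ligand (enantiomer chosen for R), and the regiodefined enolate 4 is intercepted at C5 by the iminium salt in a Mannich reaction.

**Step 2**
Reactants: 5 (3R)-2-[(dimethylamino)methyl]-3-methyl-3-(4-methylpent-3-en-1-yl)cyclohexan-1-one
Product: 7 (R)-3-methyl-2-methylidene-3-(4-methylpent-3-en-1-yl)cyclohexan-1-one, via ammonium iodide 6 (not isolated)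
Conditions: MeI, Et2O, 25 °C; then aq. NaHCO3, CH2Cl2, 25 °C
Reagents that add atoms: none
Why: N-Methylation to the quaternary ammonium salt and mild-base β-elimination (Hofmann-type elimination of a Mannich base) should unveil the exocyclic enone, which the adjacent quaternary centre shields from dimerization.

**Step 3**
Reactants: 7 (R)-3-methyl-2-methylidene-3-(4-methylpent-3-en-1-yl)cyclohexan-1-one
Product: 10 (4aR,7R,8aR)-4a-methyl-7-(prop-1-en-2-yl)octahydronaphthalen-1(2H)-one, via chloro(methyl)aluminium enolate 8 (not isolated), via cis-fused C5 epimer 9 (not isolated)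
Conditions: Me2AlCl (1.5 equiv), CH2Cl2, −78 to −20 °C; aq. NH4Cl; then NaOMe (cat.), MeOH, 25 °C
Reagents that add atoms: none
Why: Me2AlCl binds the s-cis enone (C4=O/C5=C6) and the C7 terminus of the trisubstituted C7=C11 olefin adds to C6, the developing C11 cation losing a methyl proton to the aluminate (methane) to leave the isopropenyl group and enolate 8; this is a Lewis acid-promoted intramolecular conjugate ene (cation–olefin) cyclization, a known reaction type of enones with tethered trisubstituted olefins. Ring B closes as a six-membered ring, exo with respect to the C7=C11 olefin (6-exo-trig) and endo with respect to the enone. C7 is set in a chair-like transition state in which the chain on C10 is equatorial on ring A (the only geometry that brings C9 into the enone plane), the C10 methyl is axial and the C11 terminus is equatorial, which places the isopropenyl group cis to the C10 methyl (7R). C5 is controlled twice: axial protonation of 8 from the α face, anti to the axial C10 methyl, should favour the trans fusion, and NaOMe equilibrates any cis-fused 9 through this epimerizable centre to the trans ketone, in which the angular methyl has lost one syn-axial hydrogen contact to the C4 carbonyl. The step needs conjugate (C6) rather than carbonyl (C4) attack and Markovnikov use of the olefin; the unhindered exocyclic CH2, the strain of the bridged 1,2-adduct and the tertiary character of C11 secure both, and O-capture of the C11 cation by the enolate is blocked because it would give a bridgehead enol ether.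

**Step 4**
Reactants: 10 (4aR,7R,8aR)-4a-methyl-7-(prop-1-en-2-yl)octahydronaphthalen-1(2H)-one
Product: 12 Δ3 enol triflate of 10 (C4–OTf; 5α-H; 7β-isopropenyl; 10β-methyl), via potassium enolate 11 (not isolated)
Conditions: KN(SiMe3)2, THF, −78 °C; PhNTf2, −78 to 0 °C
Reagents that add atoms: N-phenylbis(trifluoromethanesulfonimide), O=S(=O)(N(c1ccccc1)S(=O)(=O)C(F)(F)F)C(F)(F)F
Why: Kinetic deprotonation by the bulky amide base should occur at the C3 methylene and not at the hindered ring-fusion C5–H, and O-triflation of the enolate fixes the Δ3 enol triflate without touching C5 (regioselective enol triflate formation).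

**Step 5**
Reactants: 12 Δ3 enol triflate of 10
Product: 13 (2R,4aR,8aR)-4a,8-dimethyl-2-(prop-1-en-2-yl)-1,2,3,4,4a,5,6,8a-octahydronaphthalene
Conditions: MeMgBr, Fe(acac)3 (5 mol %), THF/NMP, −30 to 0 °C
Reagents that add atoms: methylmagnesium bromide, C[Mg]Br
Why: Fe(acac)3-catalysed cross-coupling of the alkenyl triflate with the Grignard reagent (Kumada-type coupling) should install the C4 methyl group as a trisubstituted Δ3 olefin and leave the isopropenyl group untouched.

**Step 6**
Reactants: 13 (2R,4aR,8aR)-4a,8-dimethyl-2-(prop-1-en-2-yl)-1,2,3,4,4a,5,6,8a-octahydronaphthalene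
Product: 14 (3R,4S)-3,4-epoxyeudesm-11-ene (3α,4α-epoxide of 13)
Conditions: mCPBA (1.0 equiv), NaHCO3, CH2Cl2, −30 to 0 °C
Reagents that add atoms: 3-chloroperoxybenzoic acid, OOC(=O)c1cccc(Cl)c1
Why: Prilezhaev epoxidation is faster at the trisubstituted ring olefin than at the 1,1-disubstituted isopropenyl group, and the peracid should approach the α face because the β face is shielded by the axial C10 methyl group, which places the C4–O bond on the α face.

**Step 7**
Reactants: 14 (3R,4S)-3,4-epoxyeudesm-11-ene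
Product: 15 (1R,4aR,7R,8aR)-1,4a-dimethyl-7-(prop-1-en-2-yl)decahydronaphthalen-1-ol
Conditions: LiEt3BH, THF, 0 to 40 °C; H2O
Reagents that add atoms: none
Why: SN2 hydride opening of the trisubstituted epoxide at the secondary C3 (the tertiary C4 is shielded by the syn-axial C10 methyl) leaves the oxygen on C4 with retention, which should give the 4α tertiary alcohol with the C4 methyl β (epoxide reduction).

**Step 8**
Reactants: 16 2-bromo-4-chloro-1-iodobenzene; 17 1,3,5-trimethoxybenzene
Product: 19 (2-bromo-4-chlorophenyl)(2,4,6-trimethoxyphenyl)iodonium 4-methylbenzenesulfonate, via hydroxy(tosyloxy)iodoarene 18 (not isolated)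
Conditions: mCPBA, TsOH·H2O, MeCN, 75 °C; then 17, 75 °C
Reagents that add atoms: 4-methylbenzenesulfonic acid monohydrate, Cc1ccc(S(=O)(=O)O)cc1.O
Why: One-pot oxidation of the aryl iodide to trivalent iodine followed by electrophilic aromatic substitution on the electron-rich arene should give the unsymmetrical diaryliodonium salt carrying a non-transferable trimethoxyphenyl group (diaryliodonium salt synthesis).

**Step 9**
Reactants: 15 (1R,4aR,7R,8aR)-1,4a-dimethyl-7-(prop-1-en-2-yl)decahydronaphthalen-1-ol; 19 (2-bromo-4-chlorophenyl)(2,4,6-trimethoxyphenyl)iodonium 4-methylbenzenesulfonate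
Product: 21 (1R,4aR,7R,8aR)-1-(2-bromo-4-chlorophenoxy)-1,4a-dimethyl-7-(prop-1-en-2-yl)decahydronaphthalene, via sodium alkoxide 20 (not isolated)
Conditions: NaH, toluene, 60 °C; then 19, 25 to 50 °C
Reagents that add atoms: none
Why: Metal-free O-arylation of a tertiary alkoxide by ligand coupling at trivalent iodine tolerates steric congestion, the electron-poorer ortho-bromo aryl group should be transferred in preference to the trimethoxyphenyl group, and the C4 configuration is untouched because the alcohol C–O bond is never broken.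

**Step 10**
Reactants: 21 (1R,4aR,7R,8aR)-1-(2-bromo-4-chlorophenoxy)-1,4a-dimethyl-7-(prop-1-en-2-yl)decahydronaphthalene
Product: 22 2-[(2R,4aR,8R,8aR)-8-(2-bromo-4-chlorophenoxy)-4a,8-dimethyldecahydronaphthalen-2-yl]propan-2-ol
Conditions: Co(acac)2 (20 mol %), PhSiH3, O2 (1 atm), THF, 25 °C
Reagents that add atoms: dioxygen, O=O
Why: Mukaiyama hydration (cobalt hydride hydrogen-atom transfer, O2 trapping of the tertiary radical, reduction by the silane) should convert the only olefin present into the Markovnikov tertiary alcohol at C11 without acid that would ionize the tertiary aryl ether.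

**Step 11**
Reactants: 23 2-allyl-4-bromophenol
Product: 24 2-allyl-4-(4,4,5,5-tetramethyl-1,3,2-dioxaborolan-2-yl)phenol
Conditions: B2pin2, Pd(dppf)Cl2 (3 mol %), KOAc, 1,4-dioxane, 80 °C
Reagents that add atoms: bis(pinacolato)diboron, CC1(C)OB(B2OC(C)(C)C(C)(C)O2)OC1(C)C
Why: Miyaura borylation of the aryl bromide should proceed in the presence of the free phenol and the allyl group under the weak base KOAc.

**Step 12**
Reactants: 22 2-[(2R,4aR,8R,8aR)-8-(2-bromo-4-chlorophenoxy)-4a,8-dimethyldecahydronaphthalen-2-yl]propan-2-ol; 24 2-allyl-4-(4,4,5,5-tetramethyl-1,3,2-dioxaborolan-2-yl)phenol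
Product: 25 2-[(2R,4aR,8R,8aR)-8-{[3'-allyl-5-chloro-4'-hydroxy-(1,1'-biphenyl)-2-yl]oxy}-4a,8-dimethyldecahydronaphthalen-2-yl]propan-2-ol
Conditions: Pd(dppf)Cl2 (5 mol %), K2CO3, 1,4-dioxane/H2O, 85 °C
Reagents that add atoms: none
Why: Suzuki–Miyaura coupling should occur chemoselectively at the C–Br bond, since the aryl chloride resists oxidative addition with this catalyst, and builds the biaryl bond of the honokiol unit.

**Step 13**
Reactants: 25 2-[(2R,4aR,8R,8aR)-8-{[3'-allyl-5-chloro-4'-hydroxy-(1,1'-biphenyl)-2-yl]oxy}-4a,8-dimethyldecahydronaphthalen-2-yl]propan-2-ol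
Product: 26 2-[(2R,4aR,8R,8aR)-8-{[3',5-diallyl-4'-hydroxy-(1,1'-biphenyl)-2-yl]oxy}-4a,8-dimethyldecahydronaphthalen-2-yl]propan-2-ol (CNP0219722.1)
Conditions: allylB(pin), Pd(OAc)2 (5 mol %), XPhos (10 mol %), K3PO4, THF/H2O, 60 °C
Reagents that add atoms: allylboronic acid pinacol ester, C=CCB1OC(C)(C)C(C)(C)O1
Why: Suzuki–Miyaura allylation of the remaining aryl chloride, with a bulky dialkylbiarylphosphine to enable oxidative addition of the electron-rich C–Cl bond, should install the second allyl group para to the ether oxygen and complete the target.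

**Compound list**
1 | 3-methylcyclohex-2-en-1-one | CC1=CC(=O)CCC1 | starting material
2 | 5-bromo-2-methylpent-2-ene | CC(C)=CCCBr | starting material
3 | (4-methylpent-3-en-1-yl)magnesium bromide (not isolated) | CC(C)=CCC[Mg]Br | intermediate
4 | bromomagnesium enolate of (R)-3-methyl-3-(4-methylpent-3-en-1-yl)cyclohexanone (not isolated) | Br[Mg]OC1=C[C@@](C)(CCC=C(C)C)CCC1 | intermediate
5 | (3R)-2-[(dimethylamino)methyl]-3-methyl-3-(4-methylpent-3-en-1-yl)cyclohexan-1-one (C2 epimers) | O=C1CCC[C@](C)(CCC=C(C)C)C1CN(C)C | intermediate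
6 | trimethylammonium iodide derived from 5 (not isolated) | O=C1CCC[C@](C)(CCC=C(C)C)C1C[N+](C)(C)C.[I-] | intermediate
7 | (R)-3-methyl-2-methylidene-3-(4-methylpent-3-en-1-yl)cyclohexan-1-one | O=C1CCC[C@](C)(CCC=C(C)C)C1=C | intermediate
8 | chloro(methyl)aluminium C4=C5 enolate of 10 (7β-isopropenyl, 10β-methyl; not isolated) | C[Al](Cl)OC1=C2C[C@H](C(C)=C)CC[C@@]2(C)CCC1 | intermediate
9 | (4aR,7R,8aS)-4a-methyl-7-(prop-1-en-2-yl)octahydronaphthalen-1(2H)-one (cis-fused C5 epimer of 10; not isolated) | O=C1CCC[C@]2(C)CC[C@@H](C(C)=C)C[C@@H]21 | intermediate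
10 | (4aR,7R,8aR)-4a-methyl-7-(prop-1-en-2-yl)octahydronaphthalen-1(2H)-one (trans-fused; 5α-H, 7β-isopropenyl, 10β-methyl) | O=C1CCC[C@]2(C)CC[C@@H](C(C)=C)C[C@H]21 | intermediate
11 | potassium Δ3 enolate of 10 (not isolated) | [K+].[O-]C1=CCC[C@]2(C)CC[C@@H](C(C)=C)C[C@H]21 | intermediate
12 | Δ3 enol triflate of 10 (C4–OTf; 5α-H, 7β-isopropenyl, 10β-methyl) | O=S(=O)(OC1=CCC[C@]2(C)CC[C@@H](C(C)=C)C[C@H]21)C(F)(F)F | intermediate
13 | (2R,4aR,8aR)-4a,8-dimethyl-2-(prop-1-en-2-yl)-1,2,3,4,4a,5,6,8a-octahydronaphthalene (eudesma-3,11-diene) | CC1=CCC[C@]2(C)CC[C@@H](C(C)=C)C[C@H]21 | intermediate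
14 | (3R,4S)-3,4-epoxyeudesm-11-ene (3α,4α-epoxide; 4β-methyl, 5α-H, 7β-isopropenyl, 10β-methyl) | C[C@@]12O[C@@H]1CC[C@]3(C)CC[C@@H](C(C)=C)C[C@@H]23 | intermediate
15 | (1R,4aR,7R,8aR)-1,4a-dimethyl-7-(prop-1-en-2-yl)decahydronaphthalen-1-ol (eudesm-11-en-4α-ol) | O[C@]1(C)CCC[C@]2(C)CC[C@@H](C(C)=C)C[C@H]21 | intermediate
16 | 2-bromo-4-chloro-1-iodobenzene | Clc1ccc(I)c(Br)c1 | starting material
17 | 1,3,5-trimethoxybenzene | COc1cc(OC)cc(OC)c1 | starting material
18 | 2-bromo-4-chloro-1-[hydroxy(tosyloxy)iodo]benzene (not isolated) | OI(OS(=O)(=O)c1ccc(C)cc1)c1ccc(Cl)cc1Br | intermediate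
19 | (2-bromo-4-chlorophenyl)(2,4,6-trimethoxyphenyl)iodonium 4-methylbenzenesulfonate | COc1cc(OC)c([I+]c2ccc(Cl)cc2Br)c(OC)c1.Cc1ccc(S(=O)(=O)[O-])cc1 | intermediate
20 | sodium alkoxide of 15 (not isolated) | [Na+].[O-][C@]1(C)CCC[C@]2(C)CC[C@@H](C(C)=C)C[C@H]21 | intermediate
21 | (1R,4aR,7R,8aR)-1-(2-bromo-4-chlorophenoxy)-1,4a-dimethyl-7-(prop-1-en-2-yl)decahydronaphthalene | Clc1ccc(O[C@]2(C)CCC[C@]3(C)CC[C@@H](C(C)=C)C[C@H]32)c(Br)c1 | intermediate
22 | 2-[(2R,4aR,8R,8aR)-8-(2-bromo-4-chlorophenoxy)-4a,8-dimethyldecahydronaphthalen-2-yl]propan-2-ol | Clc1ccc(O[C@]2(C)CCC[C@]3(C)CC[C@@H](C(C)(C)O)C[C@H]32)c(Br)c1 | intermediate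
23 | 2-allyl-4-bromophenol | C=CCc1cc(Br)ccc1O | starting material
24 | 2-allyl-4-(4,4,5,5-tetramethyl-1,3,2-dioxaborolan-2-yl)phenol | C=CCc1cc(B2OC(C)(C)C(C)(C)O2)ccc1O | intermediate
25 | 2-[(2R,4aR,8R,8aR)-8-{[3'-allyl-5-chloro-4'-hydroxy-(1,1'-biphenyl)-2-yl]oxy}-4a,8-dimethyldecahydronaphthalen-2-yl]propan-2-ol | Clc1ccc(O[C@]2(C)CCC[C@]3(C)CC[C@@H](C(C)(C)O)C[C@H]32)c(-c2ccc(O)c(CC=C)c2)c1 | intermediate
26 | 2-[(2R,4aR,8R,8aR)-8-{[3',5-diallyl-4'-hydroxy-(1,1'-biphenyl)-2-yl]oxy}-4a,8-dimethyldecahydronaphthalen-2-yl]propan-2-ol (CNP0219722.1) | C=CCc1ccc(O[C@]2(C)CCC[C@]3(C)CC[C@@H](C(C)(C)O)C[C@H]32)c(-c2ccc(O)c(CC=C)c2)c1 | target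

**Step count.** Total: 13 steps. Longest linear sequence: 11 steps (steps 1–7, 9, 10, 12, 13); steps 8 and 11 prepare the two aryl fragments.

**Steps most likely to fail**

Step 3. The olefin terminus may enter through a bridged, concerted hydrogen-transfer geometry (C11 axial) instead of the chair with C11 equatorial, eroding facial control at C7, or the C11 cation may be captured by chloride. The fallback is an allylsilane-terminated (Sakurai) cyclization, which needs no hydrogen transfer. It sets out from 1: the same copper-catalysed conjugate addition, run with but-3-en-1-ylmagnesium bromide and Mannich trapping, should give (3R)-3-(but-3-en-1-yl)-2-[(dimethylamino)methyl]-3-methylcyclohexan-1-one F1. MeI and then NaHCO3 give (R)-3-(but-3-en-1-yl)-3-methyl-2-methylidenecyclohexan-1-one F2. Cross-metathesis with trimethyl(2-methylallyl)silane (second-generation Hoveyda–Grubbs catalyst, CH2Cl2, 40 °C) gives the allylsilane (R)-3-methyl-2-methylidene-3-[4-methyl-5-(trimethylsilyl)pent-3-en-1-yl]cyclohexan-1-one F3. TiCl4 (CH2Cl2, −78 °C) then closes ring B through C7 with loss of the silyl group, and NaOMe equilibration comes back to the route at 10.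

Step 9. With so hindered an alkoxide, ligand coupling at trivalent iodine may be outrun by aryne formation from the salt or by transfer of the wrong aryl group. The fallback is nucleophilic aromatic substitution followed by a Sandmeyer exchange. It sets out from 15: KN(SiMe3)2 and 2-bromo-1-fluoro-4-nitrobenzene (THF/DMF, 0 °C) should give (1R,4aR,7R,8aR)-1-(2-bromo-4-nitrophenoxy)-1,4a-dimethyl-7-(prop-1-en-2-yl)decahydronaphthalene F4. Fe/NH4Cl (EtOH/H2O, 70 °C) reduces it to 3-bromo-4-{[(1R,4aR,7R,8aR)-1,4a-dimethyl-7-(prop-1-en-2-yl)decahydronaphthalen-1-yl]oxy}aniline F5. t-BuONO/CuCl2 (MeCN, 0 to 60 °C) replaces the amino group by chlorine and comes back to the route at 21.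

Step 1. Enantiofacial discrimination may be insufficient with the long, olefin-bearing Grignard reagent, and Mannich trapping of the congested enolate may be incomplete. The fallback reverses the order in which the two groups on C10 arrive. It sets out from 2: Grignard reagent 3 adds to 3-ethoxycyclohex-2-en-1-one to give 3-ethoxy-1-(4-methylpent-3-en-1-yl)cyclohex-2-en-1-ol F6 (as its magnesium alkoxide), which dilute HCl converts to 3-(4-methylpent-3-en-1-yl)cyclohex-2-en-1-one F7 (Stork–Danheiser transposition). Copper-catalysed asymmetric conjugate addition of Me3Al (copper thiophene-2-carboxylate, Cu(O2CC4H3S), chiral phosphoramidite ligand, Et2O, −30 °C) should give the dimethylaluminium enolate of (R)-3-methyl-3-(4-methylpent-3-en-1-yl)cyclohexanone F8, which is trapped with Eschenmoser's salt to come back to the route at 5.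

**Further compounds**
F1 | step 3 | (3R)-3-(but-3-en-1-yl)-2-[(dimethylamino)methyl]-3-methylcyclohexan-1-one | O=C1CCC[C@](C)(CCC=C)C1CN(C)C
F2 | step 3 | (R)-3-(but-3-en-1-yl)-3-methyl-2-methylidenecyclohexan-1-one | O=C1CCC[C@](C)(CCC=C)C1=C
F3 | step 3 | (R)-3-methyl-2-methylidene-3-[4-methyl-5-(trimethylsilyl)pent-3-en-1-yl]cyclohexan-1-one (E/Z mixture) | O=C1CCC[C@](C)(CCC=C(C)C[Si](C)(C)C)C1=C
F4 | step 9 | (1R,4aR,7R,8aR)-1-(2-bromo-4-nitrophenoxy)-1,4a-dimethyl-7-(prop-1-en-2-yl)decahydronaphthalene | O=[N+]([O-])c1ccc(O[C@]2(C)CCC[C@]3(C)CC[C@@H](C(C)=C)C[C@H]32)c(Br)c1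
F5 | step 9 | 3-bromo-4-{[(1R,4aR,7R,8aR)-1,4a-dimethyl-7-(prop-1-en-2-yl)decahydronaphthalen-1-yl]oxy}aniline | Nc1ccc(O[C@]2(C)CCC[C@]3(C)CC[C@@H](C(C)=C)C[C@H]32)c(Br)c1
F6 | step 1 | 3-ethoxy-1-(4-methylpent-3-en-1-yl)cyclohex-2-en-1-ol | CCOC1=CC(O)(CCC=C(C)C)CCC1
F7 | step 1 | 3-(4-methylpent-3-en-1-yl)cyclohex-2-en-1-one | O=C1C=C(CCC=C(C)C)CCC1
F8 | step 1 | dimethylaluminium enolate of (R)-3-methyl-3-(4-methylpent-3-en-1-yl)cyclohexanone | C[Al](C)OC1=C[C@@](C)(CCC=C(C)C)CCC1
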